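I decided to judge this flask by how far its catalyst charge can reach, not by how fast it starts.

- north-east: left-handed substrate 46 mM; right-handed substrate 46 mM; solid reagent 8 equiv; free catalyst 0.053 mol%; added ligand 73 µM; run made earlier
- flask: left-handed substrate 46 mM; solid reagent 4.00 equiv; free catalyst 0.053 mol%; added ligand 73 µM; right-handed substrate 46 mM; time 6.0 d

north-east run (percent of the left-handed substrate and right-handed substrate together charged)

| time / h | left-handed substrate / % | right-handed substrate / % | left-handed product / % |
|---|---|---|---|
| 3.00 | 45 | 48 | 4 |
| 8.00 | 44 | 42 | 12 |
| 15.0 | 38 | 38 | 25 |
| 25.0 | 35 | 33 | 35 |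
| 30.0 | 30 | 28 | 36 |
| 40.0 | 27 | 27 | 43 |

(each reading ± 2 percentage points)

- free catalyst is single-handed; left-handed substrate and right-handed substrate are mirror images of each other, charged as a racemate, each of them at the stated concentration
- solid reagent is a solid; its amount is given per volume of the solution
- the numbers in the tables scatter with a standard deviation of 2 percentage points
- at the start none of the solid reagent is in solution
- an excess is the difference of the two amounts in percent of their sum
- an excess is below zero if the other one leads

- part of the left-handed substrate and right-handed substrate charged together that has reacted at 6.0 d
- excess of left-handed product over right-handed product in the product at 6.0 d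
- excess of right-handed substrate over left-handed substrate among what is left of the two at 6.0 d

My reckoning, built from the north-east run, used the sum of the two substrates, which fell together.

1. Main step. I took the mean pseudo-first-order constant up to 15.0 h, 0.0183 h⁻¹. Held constant, it gave 92.8 % reacted at 6.0 d.

2. Fading. From 15.0 h to 40.0 h the mean constant was lower, 0.0137 h⁻¹. I let each mean stand for the constant at the middle of its window and assumed exponential fading, so the fading time was 68.6 h. Replacing the curve by its mean cost about 0.553 % of the later constant, and each reading scatters by 2 percentage points, so this time is loose. Read back to the start, the constant came to 0.0204 h⁻¹. I estimated the reach, the whole fall in ln of the substrate sum as the rate fades, as this starting constant times the fading time: 1.40. By 6.0 d I reckoned a fall of 1.23, so 70.7 % reacted.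

3. The rest. The flask's solid reagent, 184 mM, exceeds the 92.0 mM of substrate, so, assuming one per substrate, I kept the constants. At 40.0 h the two substrates of the north-east run read equal, and product against loss read as an excess of 87.0 %; I put eS at zero.

The forecast, calling the run “perhaps slowing slightly”, gave 85 %, 88 % and 0 %. Its conversion stands above mine.

The flask gave 67.3 %, 88.2 % and 0.0254 %.

    solid reagent ⇌ partner, rate k1*(cs1 - [partner]) while solid is left; crystals form when [partner] > cs1 (solubility = 41.0 mM, k = 2.31 h⁻¹)
    partner + free catalyst + left-handed substrate → free catalyst + left-handed product (k = 65200 L² mol⁻² h⁻¹)
    free catalyst → spent catalyst (k = 0.0277 h⁻¹)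
    partner + free catalyst + right-handed substrate → free catalyst + right-handed product (k = 4060 L² mol⁻² h⁻¹)
    left-handed substrate ⇌ right-handed substrate (k = 3.13 h⁻¹)
    free catalyst + added ligand ⇌ idle complex (K = 8800 L mol⁻¹, k = 4010 L mol⁻¹ h⁻¹)

Free catalyst has a half-life of 1.0 d by its passing into spent catalyst, short against the 6.0 d of the flask, and at 6.00 d 91.4 % of the catalyst charged stood as spent catalyst. The flask's fall in ln was 1.12, a little below my 1.23.

In the neighbour flask with 0.013 mol% of free catalyst, the reach taken in proportion to the catalyst charge, with the same fading time, gives a fall by 6.0 d of 0.301, so 26.0 % reacted. The computed result is 24.1 %.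

The runs come from a simulation on assumed constants; noise was put on by code.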